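Cycloshizukaol A is cut at both tetrasubstituted C4=C5 alkenes (lindenane numbering). These bonds are shared by each cyclopentene ring and the twelve-membered ring. Each C5 is the γ-carbon of a C6=C7–C8=O cyclohexenone and sits 1,5 to C4 across C10 and the cis-cyclopropane (C1, C3), so a C4 ketone invites a vinylogous aldol condensation. The key step does this twice, transannularly. A C2-symmetric eighteen-membered bis(enone) bis(cyclopropyl ketone) contracts to the twelve-membered ring and gains both bicyclo[3.1.0]hexene units and both dienones in one operation. The macrocycle comes from head-to-tail cyclodimerisation of one enantiopure monomer carrying a thioester and a neopentyl iodide.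

Key step: step 13

Numbering (each half): cyclopropane C1–C2–C3. C4 bears C15H2. C5 is the ring-fusion carbon. The six-membered ring is C5–C10 (C8 ketone, C9 carbinol, C10 quaternary with methyl C14). C11 is the quaternary ester carbon (C12 ester, C13 methyl). C15 of one half is bonded to C11 of the other.

Assumption: the enantiomer named for each chiral controller (auxiliary in step 2, catalyst in step 5) is taken to deliver the drawn configuration by the accepted facial models; if a sense proves opposite, the antipodal controller is used and nothing else changes. For the catalyst in step 7, the sense of induction is to be established on the first run.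

Step 1
Reactants: 1 methyl 2-methyl-3-oxobutanoate; 2 D-valine tert-butyl ester
Product: 3 methyl (Z)-3-{[(R)-1-tert-butoxy-3-methyl-1-oxobutan-2-yl]amino}-2-methylbut-2-enoate
Conditions: BF3·OEt2 (cat.), benzene, reflux, Dean–Stark trap
Reagents that add atoms: D-valine tert-butyl ester CC(C)[C@@H](N)C(=O)OC(C)(C)C
Why: Acid-catalysed enamine condensation of a β-keto ester with a primary amine should give the hydrogen-bonded (Z)-enamino ester, with no new stereocentre and the valine centre untouched.

Step 2
Reactants: 3 enamino ester; 4 diiodomethane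
Product: 6 methyl (R)-2-(iodomethyl)-2-methyl-3-oxobutanoate, via iodomethylated ketimine 5 (not isolated)
Conditions: LiN(i-Pr)2, toluene, HMPA (1 equiv), −78 °C; CH2I2, −78 to −20 °C; then 1 M aq. citric acid, THF, rt
Reagents that add atoms: diiodomethane ICI; water O
Why: Auxiliary-controlled alkylation of a chelated lithio-enamine (aza-enolate): lithium is held by the nitrogen and both ester carbonyls, CH2I2 should enter from the Re face under these conditions and set C11 as R, and mild acid hydrolysis of ketimine 5 returns the ketone and the auxiliary.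

Step 3
Reactants: 6 methyl (R)-2-(iodomethyl)-2-methyl-3-oxobutanoate
Product: 7 methyl (R)-2-(iodomethyl)-2-methyl-3-(trifluoromethylsulfonyloxy)but-3-enoate
Conditions: KN(SiMe3)2, THF, −78 °C; PhNTf2, −78 to −20 °C
Reagents that add atoms: N-phenylbis(trifluoromethanesulfonimide) O=S(=O)(N(c1ccccc1)S(=O)(=O)C(F)(F)F)C(F)(F)F
Why: Enol triflate formation: the ketone can enolise only towards its methyl group because C11 is quaternary, O-sulfonylation of the potassium enolate should give the 1,1-disubstituted vinyl triflate, and the neopentyl iodide is inert at this temperature.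

Step 4
Reactants: 7 enol triflate; 8 tributyl(vinyl)stannane
Product: 9 methyl (R)-2-(iodomethyl)-2-methyl-3-methylenepent-4-enoate
Conditions: Pd(PPh3)4 (5 mol %), LiCl (3 equiv), THF, 60 °C
Reagents that add atoms: tributyl(vinyl)stannane C=C[Sn](CCCC)(CCCC)CCCC
Why: Stille coupling: the vinyl triflate should add to zerovalent palladium far faster than the neopentyl iodide, and vinyl transfer from tin gives the 2-substituted butadiene (C5=C6–C7=C8) under neutral conditions that leave C11 untouched.

Step 5
Reactants: 9 diene; 10 methacrolein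
Product: 11 methyl (R)-2-[(R)-4-formyl-4-methylcyclohex-1-en-1-yl]-3-iodo-2-methylpropanoate
Conditions: (R)-α,α-diphenylprolinol-derived B-o-tolyl oxazaborolidine activated with Tf2NH (20 mol %), CH2Cl2, −78 to −40 °C
Reagents that add atoms: methacrolein CC(=C)C=O
Why: Catalytic enantioselective Diels–Alder reaction: the 2-substituted diene should add in the "para" sense (C5–C10 and C8–C9 bonds), and the boron-bound s-trans enal is shielded on one face by the catalyst aryl group, which sets the quaternary C10 under catalyst control, C11 being too remote to interfere.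

Step 6
Reactants: 11 aldehyde; 12 methyltriphenylphosphonium bromide
Product: 13 methyl (R)-3-iodo-2-methyl-2-[(R)-4-methyl-4-vinylcyclohex-1-en-1-yl]propanoate
Conditions: Ph3PCH3Br, KOt-Bu, THF, 0 °C
Reagents that add atoms: methyltriphenylphosphonium bromide C[P+](c1ccccc1)(c1ccccc1)c1ccccc1.[Br-]
Why: Wittig methylenation of a non-enolisable neopentyl aldehyde should give the C1=C2 vinyl group without touching the hindered methyl ester, the iodide or either stereocentre.

Step 7
Reactants: 13 vinyl compound; 14 tert-butyl diazoacetate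
Product: 15 tert-butyl (1S,2R)-2-{(R)-4-[(R)-1-iodo-3-methoxy-2-methyl-3-oxopropan-2-yl]-1-methylcyclohex-3-en-1-yl}cyclopropane-1-carboxylate
Conditions: chiral aryliridium–salen complex Ir(salen*)(C6H4Me-4) (2 mol %; salen* = 2'-phenylbinaphthyl salen of trans-cyclohexane-1,2-diamine, in the enantiomeric series that gives 15), THF, −78 to −30 °C, slow addition of 14
Reagents that add atoms: tert-butyl diazoacetate CC(C)(C)OC(=O)C=[N+]=[N-]
Why: cis-Selective catalytic asymmetric cyclopropanation with an iridium–salen carbene: the monosubstituted C1=C2 alkene should react in preference to the hindered trisubstituted C6=C7 alkene, and the catalyst sets C1 (R) and C3 (S) with C4 and C10 cis.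

Step 8
Reactants: 15 cyclopropane ester
Product: 17 tert-butyl (1S,2R)-2-{(S)-4-[(R)-1-iodo-3-methoxy-2-methyl-3-oxopropan-2-yl]-1-methyl-5-oxocyclohex-3-en-1-yl}cyclopropane-1-carboxylate, via C8 allylic alcohol 16 (not isolated)
Conditions: SeO2 (0.3 equiv), t-BuOOH (3 equiv), CH2Cl2, rt; filtration through silica; then Dess–Martin periodinane, CH2Cl2, 0 °C
Reagents that add atoms: selenium dioxide O=[Se]=O; tert-butyl hydroperoxide CC(C)(C)OO
Why: Selenium dioxide allylic oxidation (ene reaction, then [2,3]-shift) should attack the ring CH2 on the more substituted alkene terminus, here C8 since C11 has no hydrogen, and immediate Dess–Martin oxidation of crude 16 gives the enone before the C8 alcohol can lactonise onto the C12 ester; the C8 centre is erased.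

Step 9
Reactants: 17 enone
Product: 19 tert-butyl (1S,2R)-2-{(1R,6R)-6-[(tert-butyldimethylsilyl)oxy]-4-[(R)-1-iodo-3-methoxy-2-methyl-3-oxopropan-2-yl]-1-methyl-5-oxocyclohex-3-en-1-yl}cyclopropane-1-carboxylate, via lithium C9 alkoxide 18 (not isolated)
Conditions: LiN(SiMe3)2, THF, −78 °C; 2-(phenylsulfonyl)-3-phenyloxaziridine, −78 °C; then t-BuMe2SiOTf, −78 to 0 °C
Reagents that add atoms: 2-(phenylsulfonyl)-3-phenyloxaziridine O=S(=O)(c1ccccc1)N1OC1c1ccccc1; tert-butyldimethylsilyl triflate CC(C)(C)[Si](C)(C)OS(=O)(=O)C(F)(F)F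
Why: Kinetic α'-deprotonation of the enone at C9 and electrophilic hydroxylation with an N-sulfonyloxaziridine: the reagent should approach C9 anti to the bulky cis-substituted cyclopropyl group on C10, that is syn to the C14 methyl, which sets C9 as R, and the lithium alkoxide 18 is silylated in the same flask.

Step 10
Reactants: 19 silyl ether tert-butyl ester
Product: 20 (1S,2R)-2-{(1R,6R)-6-[(tert-butyldimethylsilyl)oxy]-4-[(R)-1-iodo-3-methoxy-2-methyl-3-oxopropan-2-yl]-1-methyl-5-oxocyclohex-3-en-1-yl}cyclopropane-1-carboxylic acid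
Conditions: 85% aq. H3PO4, toluene, rt
Reagents that add atoms: none
Why: Acidolysis (alkyl–oxygen cleavage) of the tert-butyl ester with aqueous phosphoric acid should leave the methyl ester, the silyl ether, the iodide and the cyclopropane intact.

Step 11
Reactants: 20 acid
Product: 21 S-ethyl (1S,2R)-2-{(1R,6R)-6-[(tert-butyldimethylsilyl)oxy]-4-[(R)-1-iodo-3-methoxy-2-methyl-3-oxopropan-2-yl]-1-methyl-5-oxocyclohex-3-en-1-yl}cyclopropane-1-carbothioate
Conditions: EtSH, EDC·HCl, DMAP (cat.), CH2Cl2, 0 °C to rt
Reagents that add atoms: ethanethiol CCS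
Why: Carbodiimide (Steglich-type) thioesterification should activate only the free C4 acid and does not epimerise the cyclopropane.

Step 12
Reactants: 21 thioester iodide (two molecules)
Product: 24 C2-symmetric eighteen-membered head-to-tail cyclodimer in which each half is a (9R,10R)-9-silyloxycyclohex-6-en-8-one bearing on C10 a (1R,3S)-cis-cyclopropyl C4 ketone whose C15H2 is bonded to (11R)-C11 of the other half, via monomeric zinc reagent 22 (not isolated), via linear dimer zinc reagent 23 (not isolated)
Conditions: Zn dust (activated with 1,2-dibromoethane and Me3SiCl), LiCl, THF, 40 °C; decant from excess zinc; syringe-pump addition to PdCl2(PPh3)2 (10 mol %) in toluene (final 5 mM), rt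
Reagents that add atoms: none
Why: Zinc insertion into the β-iodo ester gives a zinc homoenolate that tolerates enone, ester and thioester, and the Fukuyama ketone synthesis (palladium-catalysed thioester–organozinc coupling) should join C15 to C4 first between two molecules (23) and then within the linear dimer; closure within one monomer would need an impossibly strained nine-membered bridge, and no stereocentre is involved.

Step 13
Reactants: 24 eighteen-membered macrocycle
Product: 26 9,9'-bis(tert-butyldimethylsilyl) ether of cycloshizukaol A, via half-closed fifteen-membered dienone 25 (not isolated)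
Conditions: KOt-Bu (0.4 equiv), t-BuOH–THF (1:4), 4 Å molecular sieves, 5 mM, 0 to 45 °C
Reagents that add atoms: none
Why: Catalytic KOt-Bu reversibly removes a C5–H (γ to C8=O) to give the linear dienolate O–C8=C7–C6=C5, whose γ-carbon adds to the C4 ketone held 1,5 to it by the cis-cyclopropane, and E1cB loss of hydroxide from the tertiary aldolate gives the C4=C5–C6=C7–C8=O dienone; the sequence then repeats in the second half of 25. The closest known reaction type is the intramolecular vinylogous (γ-selective) aldol condensation of cyclohexenones. Each of the two five-membered rings closes in the 5-(enolexo)-exo-trig mode, and each closure shortens the large ring by three atoms (eighteen to fifteen to twelve). No stereocentre is created in the product (the C4 carbinol and C5 methine are transient); C1, C9, C10 and C11 are carried through, and epimerisation at C3 of the cyclopropyl ketone is harmless because only the cis isomer can cyclise and the trans isomer returns through the enolate. The step needs C5 rather than C7 or C9 as the nucleophilic site: attack through C7 would give a bridged seven-membered ring with a new quaternary centre, and the aldol through C9 is reversible and cannot dehydrate because C9 carries the silyloxy group, so only the C5 pathway drains irreversibly into the conjugated dienone. The C15 enolates of the C4 ketones can reach only three- or four-membered closures and stay spectators.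

Step 14
Reactants: 26 bis(silyl ether)
Product: 27 cycloshizukaol A
Conditions: HF·pyridine, pyridine, THF, 0 °C to rt
Reagents that add atoms: none
Why: Fluoride-mediated cleavage of the two silyl ethers under buffered conditions should free the C9 alcohols without enolising C9 or opening the vinylcyclopropanes.

Compound list
1 | methyl 2-methyl-3-oxobutanoate | COC(=O)C(C)C(C)=O | starting material
2 | D-valine tert-butyl ester | CC(C)[C@@H](N)C(=O)OC(C)(C)C | starting material
3 | methyl (Z)-3-{[(R)-1-tert-butoxy-3-methyl-1-oxobutan-2-yl]amino}-2-methylbut-2-enoate | COC(=O)/C(C)=C(/C)N[C@H](C(C)C)C(=O)OC(C)(C)C | intermediate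
4 | diiodomethane | ICI | starting material
5 | methyl (R)-3-{[(R)-1-tert-butoxy-3-methyl-1-oxobutan-2-yl]imino}-2-(iodomethyl)-2-methylbutanoate (not isolated) | COC(=O)[C@](C)(CI)C(C)=N[C@H](C(C)C)C(=O)OC(C)(C)C | intermediate
6 | methyl (R)-2-(iodomethyl)-2-methyl-3-oxobutanoate | CC(=O)[C@](C)(C(=O)OC)CI | intermediate
7 | methyl (R)-2-(iodomethyl)-2-methyl-3-(trifluoromethylsulfonyloxy)but-3-enoate | C=C(OS(=O)(=O)C(F)(F)F)[C@](C)(C(=O)OC)CI | intermediate
8 | tributyl(vinyl)stannane | C=C[Sn](CCCC)(CCCC)CCCC | starting material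
9 | methyl (R)-2-(iodomethyl)-2-methyl-3-methylenepent-4-enoate | C=CC(=C)[C@](C)(C(=O)OC)CI | intermediate
10 | methacrolein | CC(=C)C=O | starting material
11 | methyl (R)-2-[(R)-4-formyl-4-methylcyclohex-1-en-1-yl]-3-iodo-2-methylpropanoate | O=C[C@@]1(C)CC=C(CC1)[C@](C)(C(=O)OC)CI | intermediate
12 | methyltriphenylphosphonium bromide | C[P+](c1ccccc1)(c1ccccc1)c1ccccc1.[Br-] | starting material
13 | methyl (R)-3-iodo-2-methyl-2-[(R)-4-methyl-4-vinylcyclohex-1-en-1-yl]propanoate | C=C[C@@]1(C)CC=C(CC1)[C@](C)(C(=O)OC)CI | intermediate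
14 | tert-butyl diazoacetate | CC(C)(C)OC(=O)C=[N+]=[N-] | starting material
15 | cis-cyclopropane tert-butyl ester (1R,3S,10R,11R) | CC(C)(C)OC(=O)[C@H]2C[C@H]2[C@@]1(C)CC=C(CC1)[C@](C)(C(=O)OC)CI | intermediate
16 | C8 allylic alcohol, both C8 epimers (not isolated) | CC(C)(C)OC(=O)[C@H]2C[C@H]2[C@@]1(C)CC=C(C(O)C1)[C@](C)(C(=O)OC)CI | intermediate
17 | C8 enone (1R,3S,10S,11R) | CC(C)(C)OC(=O)[C@H]2C[C@H]2[C@@]1(C)CC=C(C(=O)C1)[C@](C)(C(=O)OC)CI | intermediate
18 | lithium alkoxide of the (9R)-9-hydroxy enone (not isolated) | CC(C)(C)OC(=O)[C@H]2C[C@H]2[C@@]1(C)CC=C(C(=O)[C@@H]1[O-])[C@](C)(C(=O)OC)CI.[Li+] | intermediate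
19 | (9R)-9-silyloxy enone tert-butyl ester (1R,3S,9R,10R,11R) | CC(C)(C)OC(=O)[C@H]2C[C@H]2[C@@]1(C)CC=C(C(=O)[C@@H]1O[Si](C)(C)C(C)(C)C)[C@](C)(C(=O)OC)CI | intermediate
20 | C4 carboxylic acid | OC(=O)[C@H]2C[C@H]2[C@@]1(C)CC=C(C(=O)[C@@H]1O[Si](C)(C)C(C)(C)C)[C@](C)(C(=O)OC)CI | intermediate
21 | C4 S-ethyl thioester, C15 iodide (monomer) | CCSC(=O)[C@H]2C[C@H]2[C@@]1(C)CC=C(C(=O)[C@@H]1O[Si](C)(C)C(C)(C)C)[C@](C)(C(=O)OC)CI | intermediate
22 | monomeric C15 zinc iodide of 21 (not isolated) | CCSC(=O)[C@H]2C[C@H]2[C@@]1(C)CC=C(C(=O)[C@@H]1O[Si](C)(C)C(C)(C)C)[C@](C)(C(=O)OC)C[Zn]I | intermediate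
23 | linear head-to-tail dimer, thioester and zinc iodide termini (not isolated) | CCSC(=O)[C@H]2C[C@H]2[C@@]1(C)CC=C(C(=O)[C@@H]1O[Si](C)(C)C(C)(C)C)[C@](C)(C(=O)OC)CC(=O)[C@H]4C[C@H]4[C@@]3(C)CC=C(C(=O)[C@@H]3O[Si](C)(C)C(C)(C)C)[C@](C)(C(=O)OC)C[Zn]I | intermediate
24 | C2-symmetric eighteen-membered bis(enone) bis(cis-cyclopropyl ketone) | COC(=O)[C@]1(C)CC(=O)[C@H]2C[C@H]2[C@@]3(C)CC=C(C(=O)[C@@H]3O[Si](C)(C)C(C)(C)C)[C@](C)(C(=O)OC)CC(=O)[C@H]4C[C@H]4[C@@]5(C)CC=C1C(=O)[C@@H]5O[Si](C)(C)C(C)(C)C | intermediate
25 | half-closed fifteen-membered compound, one dienone and one open half (not isolated) | COC(=O)[C@]1(C)CC(=O)[C@H]2C[C@H]2[C@@]3(C)CC=C(C(=O)[C@@H]3O[Si](C)(C)C(C)(C)C)[C@](C)(C(=O)OC)CC4=C5C=C1C(=O)[C@H](O[Si](C)(C)C(C)(C)C)[C@@]5(C)[C@@H]6C[C@H]46 | intermediate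
26 | 9,9'-bis(tert-butyldimethylsilyl) ether of cycloshizukaol A | COC(=O)[C@]1(C)CC2=C3C=C(C(=O)[C@H](O[Si](C)(C)C(C)(C)C)[C@@]3(C)[C@@H]3C[C@H]23)[C@](C)(C(=O)OC)CC2=C3C=C1C(=O)[C@H](O[Si](C)(C)C(C)(C)C)[C@@]3(C)[C@@H]1C[C@H]21 | intermediate
27 | cycloshizukaol A (1R,3S,9R,10S,11R in each half) | COC(=O)[C@]1(C)CC2=C3C=C(C(=O)[C@H](O)[C@@]3(C)[C@@H]3C[C@H]23)[C@](C)(C(=O)OC)CC2=C3C=C1C(=O)[C@H](O)[C@@]3(C)[C@@H]1C[C@H]21 | target

Total step count: 14. Longest linear sequence: 14 (steps 1 to 14; both halves come from the same monomer).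

Steps most likely to fail

Step 12. Linear oligomerisation and protonation of the zinc reagent may outrun the eighteen-membered ring closure, because both coupling partners sit in one molecule. The fallback replaces the cyclodimerisation by a stepwise assembly. It sets out from 19 and 21 and returns at 24.
- Zinc insertion into 19 gives the zinc reagent of the tert-butyl ester F1.
- After removal of excess zinc, F1 is coupled (PdCl2(PPh3)2, toluene, rt) with one equivalent of 21. The neopentyl iodide of 21 is inert to zerovalent palladium at room temperature. This gives the linear keto dimer with tert-butyl ester and iodide termini F2.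
- Aqueous H3PO4 frees the linear dimer acid F3, and EtSH/EDC gives the linear dimer thioester iodide F4.
- Zinc insertion then gives 23, and a now unimolecular Fukuyama closure at 1 mM gives 24.

Step 13. Three things may go wrong. The aldol equilibrium at the hindered C4 ketone may lie on the open side. The second closure may be slowed by strain building in the shrinking ring. Prolonged exposure to base may epimerise C9. The fallback closes the same C4–C5 bond in the monomer on a stronger electrophile and makes the large ring afterwards. It sets out from 21 and returns at 26.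
- KN(SiMe3)2 (THF, −78 to 0 °C) triggers a vinylogous Dieckmann condensation of the C5 dienolate on the thioester. It is driven by the stabilised vinylogous 1,3-diketonate and gives the closed monomer 4-hydroxy dienone F5.
- PhNTf2 gives the C4 enol triflate F6.
- Zinc insertion into the neopentyl iodide gives the zinc reagent of the triflate F7.
- A head-to-tail double Negishi coupling (PdCl2(dppf), THF, 5 mM) runs through the linear triflate–zinc dimer F8, joins C15 to C4 twice and gives 26.

Step 7. Carbene transfer to a vinyl group next to a quaternary carbon may be sluggish. Carbene dimerisation could then take over and cis selectivity could erode. The fallback builds the cis-cyclopropane from a Z-alkene under reagent control. It sets out from 11 and returns at 15.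
- Still–Gennari olefination (methyl bis(2,2,2-trifluoroethyl)phosphonoacetate, KN(SiMe3)2, 18-crown-6) gives the (Z)-enoate F9.
- i-Bu2AlH (CH2Cl2, −78 °C) reduces the unhindered conjugated ester in preference to the quaternary one and gives the (Z)-allylic alcohol F10.
- A dioxaborolane-directed asymmetric Simmons–Smith cyclopropanation (Zn(CH2I)2, (4R,5R)-2-butyl-N,N,N',N'-tetramethyl-1,3,2-dioxaborolane-4,5-dicarboxamide) gives the cis-cyclopropylmethanol F11.
- TEMPO/PhI(OAc)2 in aqueous MeCN gives the cis-cyclopropane acid F12.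
- Boc2O/DMAP/t-BuOH gives 15.

Further compounds
F1 | step 12 | zinc reagent of the tert-butyl ester | CC(C)(C)OC(=O)[C@H]2C[C@H]2[C@@]1(C)CC=C(C(=O)[C@@H]1O[Si](C)(C)C(C)(C)C)[C@](C)(C(=O)OC)C[Zn]I
F2 | step 12 | linear keto dimer with tert-butyl ester and iodide termini | CC(C)(C)OC(=O)[C@H]2C[C@H]2[C@@]1(C)CC=C(C(=O)[C@@H]1O[Si](C)(C)C(C)(C)C)[C@](C)(C(=O)OC)CC(=O)[C@H]4C[C@H]4[C@@]3(C)CC=C(C(=O)[C@@H]3O[Si](C)(C)C(C)(C)C)[C@](C)(C(=O)OC)CI
F3 | step 12 | linear dimer acid | OC(=O)[C@H]2C[C@H]2[C@@]1(C)CC=C(C(=O)[C@@H]1O[Si](C)(C)C(C)(C)C)[C@](C)(C(=O)OC)CC(=O)[C@H]4C[C@H]4[C@@]3(C)CC=C(C(=O)[C@@H]3O[Si](C)(C)C(C)(C)C)[C@](C)(C(=O)OC)CI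
F4 | step 12 | linear dimer thioester iodide | CCSC(=O)[C@H]2C[C@H]2[C@@]1(C)CC=C(C(=O)[C@@H]1O[Si](C)(C)C(C)(C)C)[C@](C)(C(=O)OC)CC(=O)[C@H]4C[C@H]4[C@@]3(C)CC=C(C(=O)[C@@H]3O[Si](C)(C)C(C)(C)C)[C@](C)(C(=O)OC)CI
F5 | step 13 | closed monomer 4-hydroxy dienone | OC2=C3C=C(C(=O)[C@H](O[Si](C)(C)C(C)(C)C)[C@@]3(C)[C@@H]3C[C@H]23)[C@](C)(C(=O)OC)CI
F6 | step 13 | C4 enol triflate | O=S(=O)(OC2=C3C=C(C(=O)[C@H](O[Si](C)(C)C(C)(C)C)[C@@]3(C)[C@@H]3C[C@H]23)[C@](C)(C(=O)OC)CI)C(F)(F)F
F7 | step 13 | zinc reagent of the triflate | O=S(=O)(OC2=C3C=C(C(=O)[C@H](O[Si](C)(C)C(C)(C)C)[C@@]3(C)[C@@H]3C[C@H]23)[C@](C)(C(=O)OC)C[Zn]I)C(F)(F)F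
F8 | step 13 | linear triflate–zinc dimer | O=S(=O)(OC2=C3C=C(C(=O)[C@H](O[Si](C)(C)C(C)(C)C)[C@@]3(C)[C@@H]3C[C@H]23)[C@](C)(C(=O)OC)CC4=C5C=C(C(=O)[C@H](O[Si](C)(C)C(C)(C)C)[C@@]5(C)[C@@H]5C[C@H]45)[C@](C)(C(=O)OC)C[Zn]I)C(F)(F)F
F9 | step 7 | (Z)-enoate | COC(=O)/C=C\[C@@]1(C)CC=C(CC1)[C@](C)(C(=O)OC)CI
F10 | step 7 | (Z)-allylic alcohol | OC/C=C\[C@@]1(C)CC=C(CC1)[C@](C)(C(=O)OC)CI
F11 | step 7 | cis-cyclopropylmethanol | OC[C@H]2C[C@H]2[C@@]1(C)CC=C(CC1)[C@](C)(C(=O)OC)CI
F12 | step 7 | cis-cyclopropane acid | OC(=O)[C@H]2C[C@H]2[C@@]1(C)CC=C(CC1)[C@](C)(C(=O)OC)CI
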